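| flask | solid substrate | remark | time |
|---|---|---|---|
| noon | 0.21 M | run made earlier |  |
| autumn | 0.48 M | run made earlier |  |
| flask | 0.32 M |  | 3.0 h |

- noon (time / min: target / %, solid substrate / %): 15.0: 8, 31; 25.0: 9, 23; 30.0: 14, 20; 40.0: 23, 11; 60.0: 64, 0; 80.0: 90, 1; 120: 83, 0
- autumn (time / min: target / %, solid substrate / %): 15.0: 1, 69; 25.0: 5, 67; 30.0: 9, 66; 40.0: 11, 63; 60.0: 43, 29; 80.0: 88, 3; 120: 83, 0

(standard deviation of a reading: 2 percentage points)

- solid, in amounts per volume of the solution: solid substrate
- the earlier runs were read with a standard deviation of 2 percentage points
- at the start none of the solid substrate is in solution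

- the moment within 3.0 h at which there is most target
- the amount of target, in percent of the solid substrate charged, at that time

1. The charges of the autumn and noon runs stand in a ratio of 2.29, but the solid gone by 15.0 min stands in a ratio of 1.03. So the hunch of a ceiling on dissolving (a solubility limit) holds up.
2. As a reading, that ceiling is [dissolved] = 0.147 M.
3. Counting what stays solid once the solution stands at that ceiling, one minus [dissolved] over the charge gives 54.1% for this flask: the solid fraction left.
4. That value lies between noon's 30.1% and autumn's 69.4%. Both runs read their highest target at 80.0 min, 90% and 88%. So this reckoning puts the peak of this flask by 80.0 min, near those readings.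
5. The forecast gave 1.35 h and 90%, starting from this: “The solid figures show a solubility limit.”
6. The flask gives 91.3% at 1.13 h.

    target ⇌ isomer of the product (K = 0.220, k = 1.42 × 10⁻⁴ s⁻¹)
    starting material → target (k = 9.11 × 10⁻⁵ s⁻¹)
    solid substrate ⇌ starting material, rate k3*(cs3 - [starting material]) while solid is left; crystals form when [starting material] > cs3 (solubility = 0.140 M, k = 0.0398 s⁻¹)
    starting material + 2 target → 3 target (k = 0.107 M⁻² s⁻¹)

7. The solid fraction left, 54.1%, stands beside 51.9% solid in this flask at 0.300 h. The midpoint of the dissolving turnover up to 3.0 h comes at 0.401 h, and that of target passing into isomer of the product at 1.17 h, which is earlier for the dissolving.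
8. In the neighbour flask with 0.080 M charged, the ceiling over the charge is 1.84, above one, so the solid fraction left is 0%. That neighbour flask ends with 0% solid, 78.3% target and 5.92% starting material.

(The numbers in the tables are simulated from invented constants; scatter was added.)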